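**Assumptions:** Coloratanin A has no stereocentres (the carbinol carbon carries two methyls, and the prenyl alkene has two identical substituents on one carbon). Aryl MOM ethers are taken to survive MgCl₂/Et₃N and the basic or neutral Pd steps.

**Retrosynthetic overview**
1. Coloratanin A comes from a Suzuki–Miyaura coupling of 3-iodochromone **15** with aryl-Bpin **23**, followed by global MOM removal.
2. The pyranone ring is the only ring built. It closes from o-hydroxyacetophenone **11** via the DMF-DMA enaminone and I₂ cyclisation. Both benzene rings are carried in pre-formed.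
3. Acetophenone **11** comes from ortho-acetylation of phenol **9**, which comes from Ir-catalysed meta-C–H borylation and oxidation of 2-prenylresorcinol bis-MOM ether **5**, which comes from resorcinol.
4. In **9** the two ortho positions are equivalent, and the only free OH becomes O1. This fixes the prenyl group at C6, flanked by the 5- and 7-oxygens.
5. Aryl-Bpin **23** comes from 4-bromophenol by ortho-iodination, MOM protection, Sonogashira coupling with 2-methylbut-3-yn-2-ol, hydrogenation and Miyaura borylation.

**Branch A: 3-iodochromone**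

Step 1
Reactants: 1 resorcinol; 2 chloromethyl methyl ether (MOMCl)
Product: 3 1,3-bis(methoxymethoxy)benzene
Conditions: 2 (2.3 equiv), i-Pr₂NEt, CH₂Cl₂, 0 °C → rt
Reagents that add atoms: MOMCl, ClCOC
Why: Double MOM protection sets up the acetal-directed lithiation in the next step.

Step 2
Reactants: 3; 4 prenyl bromide (1-bromo-3-methylbut-2-ene)
Product: 5 2-(3-methylbut-2-en-1-yl)-1,3-bis(methoxymethoxy)benzene
Conditions: n-BuLi, THF, 0 °C → rt; then CuI (10 mol %), 4, –78 °C → rt
Reagents that add atoms: prenyl bromide, CC(C)=CCBr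
Why: Directed ortho-metalation occurs at C2, between the two OMOM groups. Cu-catalysed SN2 alkylation with prenyl bromide then gives the linear prenyl arene.

Step 3
Reactants: 5; 6 bis(pinacolato)diboron
Product: 7 2-[3,5-bis(methoxymethoxy)-4-(3-methylbut-2-en-1-yl)phenyl]-4,4,5,5-tetramethyl-1,3,2-dioxaborolane
Conditions: [Ir(OMe)(cod)]₂ (1.5 mol %), dtbpy (3 mol %), 6, THF, 80 °C
Reagents that add atoms: B₂pin₂, CC1(C)OB(OC1(C)C)B1OC(C)(C)C(C)(C)O1
Why: Ir-catalysed C–H borylation is sterically controlled. The only C–H flanked by two hydrogens is C5, meta to both OMOM groups, so it is borylated selectively.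

Step 4
Reactants: 7; 8 hydrogen peroxide
Product: 9 3,5-bis(methoxymethoxy)-4-(3-methylbut-2-en-1-yl)phenol
Conditions: 30% aq H₂O₂, NaOH (aq), THF, 0 °C → rt
Reagents that add atoms: H₂O₂, OO
Why: Oxidative C–B cleavage gives the phenol. The MOM groups and the trisubstituted alkene survive.

Step 5
Reactants: 9; 10 acetaldehyde
Product: 11 1-[2-hydroxy-4,6-bis(methoxymethoxy)-5-(3-methylbut-2-en-1-yl)phenyl]ethan-1-one
Conditions: anhydrous MgCl₂, Et₃N, 10 (10 equiv), MeCN, sealed tube, 80 °C
Reagents that add atoms: acetaldehyde, CC=O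
Why: Proposed new method: a Mg-templated ortho-C-acetylation of a free phenol. The Mg phenoxide binds acetaldehyde and delivers it to the ortho carbon through a six-membered transition state, giving the Mg alkoxide of a 1-(2-hydroxyaryl)ethanol. A second chelated acetaldehyde then accepts hydride in an Oppenauer-type step, and the chelated o-hydroxyaryl ketone drives the equilibrium. The closest known reaction is the MgCl₂/Et₃N/paraformaldehyde ortho-formylation of phenols, in which formaldehyde is also the hydride acceptor. The two ortho positions of 9 are equivalent, so a single regioisomer forms, and no stereocentre is involved.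

Step 6
Reactants: 11; 12 N,N-dimethylformamide dimethyl acetal (DMF-DMA)
Product: 13 (E)-3-(dimethylamino)-1-[2-hydroxy-4,6-bis(methoxymethoxy)-5-(3-methylbut-2-en-1-yl)phenyl]prop-2-en-1-one
Conditions: 12 (3 equiv), toluene, 100 °C
Reagents that add atoms: DMF-DMA, CN(C)C(OC)OC
Why: Condensation of the acetyl methyl with DMF-DMA (Bredereck-type) gives the push–pull enaminone. The o-OH is tolerated.

Step 7
Reactants: 13; 14 iodine
Product: 15 3-iodo-5,7-bis(methoxymethoxy)-6-(3-methylbut-2-en-1-yl)-4H-chromen-4-one
Conditions: 14, CH₂Cl₂, rt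
Reagents that add atoms: I₂, II
Why: Iodination of the enaminone α-carbon is followed by oxa-cyclisation of the only free OH onto the iminium and loss of HNMe₂ (Gammill-type 3-iodochromone synthesis). Because O1 is the sole free phenol, the prenyl ends up at C6 and C8 is H.

**Branch B: aryl-Bpin**

Step 8
Reactants: 16 4-bromophenol; 17 N-iodosuccinimide (NIS)
Product: 18 4-bromo-2-iodophenol
Conditions: 17, p-TsOH (cat.), MeCN, rt
Reagents that add atoms: NIS, O=C1CCC(=O)N1I
Why: Electrophilic iodination goes ortho to OH because the para position is blocked.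

Step 9
Reactants: 18; 2 MOMCl
Product: 19 4-bromo-2-iodo-1-(methoxymethoxy)benzene
Conditions: 2, i-Pr₂NEt, CH₂Cl₂, 0 °C → rt
Reagents that add atoms: MOMCl, ClCOC
Why: Protecting the phenol prevents benzofuran formation in the next step.

Step 10
Reactants: 19; 20 2-methylbut-3-yn-2-ol
Product: 21 4-[5-bromo-2-(methoxymethoxy)phenyl]-2-methylbut-3-yn-2-ol
Conditions: 20, PdCl₂(PPh₃)₂ (2 mol %), CuI (4 mol %), Et₃N, THF, rt
Reagents that add atoms: 2-methylbut-3-yn-2-ol, CC(C)(O)C#C
Why: Sonogashira coupling is chemoselective for C–I over C–Br at rt.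

Step 11
Reactants: 21; H₂
Product: 22 4-[5-bromo-2-(methoxymethoxy)phenyl]-2-methylbutan-2-ol
Conditions: H₂ (1 atm), 5% Pt/C, EtOAc, rt
Reagents that add atoms: none (H₂ adds only hydrogen)
Why: Pt/C reduces the alkyne to the alkane and leaves the aryl bromide intact, unlike Pd/C.

Step 12
Reactants: 22; 6 B₂pin₂
Product: 23 2-methyl-4-[2-(methoxymethoxy)-5-(4,4,5,5-tetramethyl-1,3,2-dioxaborolan-2-yl)phenyl]butan-2-ol
Conditions: 6, Pd(dppf)Cl₂ (3 mol %), KOAc, dioxane, 80 °C
Reagents that add atoms: B₂pin₂, CC1(C)OB(OC1(C)C)B1OC(C)(C)C(C)(C)O1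
Why: Miyaura borylation of the aryl bromide. The tertiary alcohol and the MOM ether are unaffected.

**Convergent coupling and deprotection**

Step 13
Reactants: 15 (3-iodochromone); 23 (aryl-Bpin)
Product: 24 5,7-bis(methoxymethoxy)-3-[3-(3-hydroxy-3-methylbutyl)-4-(methoxymethoxy)phenyl]-6-(3-methylbut-2-en-1-yl)-4H-chromen-4-one
Conditions: Pd(PPh₃)₄ (5 mol %), 2 M aq Na₂CO₃, DME, 80 °C
Reagents that add atoms: none (both coupling partners are numbered reactants)
Why: Suzuki–Miyaura coupling forms the C3–C1′ bond at the C–I bond. Carbonate is mild enough to leave the chromone ring intact.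

Step 14
Reactants: 24
Product: 25 Coloratanin A
Conditions: TMSOTf (8 equiv), 2,2′-bipyridyl (12 equiv), MeCN, 0 °C → rt; then H₂O
Reagents that add atoms: none (water only supplies hydrogen)
Why: The TMSOTf/bipyridyl method (Fujioka–Kita) removes aryl MOM ethers through pyridinium intermediates without protic acid. This avoids closure of the tertiary alcohol onto the 4′-OH to give a 2,2-dimethylchromane, and avoids cyclisation of the prenyl group onto the 5- or 7-OH. The TMS ether of the tertiary alcohol is cleaved on aqueous work-up.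

**Compound list**

| # | Name | SMILES | Role |
|---|---|---|---|
| 1 | resorcinol | Oc1cccc(O)c1 | starting material |
| 2 | chloromethyl methyl ether | ClCOC | starting material |
| 3 | 1,3-bis(methoxymethoxy)benzene | COCOc1cccc(OCOC)c1 | intermediate |
| 4 | prenyl bromide | CC(C)=CCBr | starting material |
| 5 | 2-prenyl-1,3-bis(MOM-oxy)benzene | CC(C)=CCc1c(OCOC)cccc1OCOC | intermediate |
| 6 | bis(pinacolato)diboron | CC1(C)OB(OC1(C)C)B1OC(C)(C)C(C)(C)O1 | starting material |
| 7 | 3,5-bis(MOM-oxy)-4-prenylphenyl-Bpin | CC(C)=CCc1c(OCOC)cc(B2OC(C)(C)C(C)(C)O2)cc1OCOC | intermediate |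
| 8 | hydrogen peroxide | OO | starting material |
| 9 | 3,5-bis(MOM-oxy)-4-prenylphenol | CC(C)=CCc1c(OCOC)cc(O)cc1OCOC | intermediate |
| 10 | acetaldehyde | CC=O | starting material |
| 11 | 2-hydroxy-4,6-bis(MOM-oxy)-5-prenylacetophenone | CC(=O)c1c(O)cc(OCOC)c(CC=C(C)C)c1OCOC | intermediate |
| 12 | DMF-DMA | CN(C)C(OC)OC | starting material |
| 13 | (E)-enaminone | CN(C)/C=C/C(=O)c1c(O)cc(OCOC)c(CC=C(C)C)c1OCOC | intermediate |
| 14 | iodine | II | starting material |
| 15 | 3-iodo-5,7-bis(MOM-oxy)-6-prenylchromone | O=c1c(I)coc2cc(OCOC)c(CC=C(C)C)c(OCOC)c12 | intermediate |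
| 16 | 4-bromophenol | Oc1ccc(Br)cc1 | starting material |
| 17 | N-iodosuccinimide | O=C1CCC(=O)N1I | starting material |
| 18 | 4-bromo-2-iodophenol | Oc1ccc(Br)cc1I | intermediate |
| 19 | 4-bromo-2-iodo-1-(MOM-oxy)benzene | COCOc1ccc(Br)cc1I | intermediate |
| 20 | 2-methylbut-3-yn-2-ol | CC(C)(O)C#C | starting material |
| 21 | aryl alkyne | COCOc1ccc(Br)cc1C#CC(C)(C)O | intermediate |
| 22 | aryl bromide (saturated side chain) | COCOc1ccc(Br)cc1CCC(C)(C)O | intermediate |
| 23 | aryl-Bpin | COCOc1ccc(B2OC(C)(C)C(C)(C)O2)cc1CCC(C)(C)O | intermediate |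
| 24 | tetra-MOM isoflavone | O=c1c(-c2ccc(OCOC)c(CCC(C)(C)O)c2)coc2cc(OCOC)c(CC=C(C)C)c(OCOC)c12 | intermediate |
| 25 | Coloratanin A | CC(C)=CCc1c(O)cc2occ(-c3ccc(O)c(CCC(C)(C)O)c3)c(=O)c2c1O | target |

**Step count:** 14 steps in total. The longest linear sequence is 9 steps (steps 1–7, 13 and 14), which is 64% of the total.

**Three steps most likely to fail**
1. **Step 5 (Mg/acetaldehyde ortho-acetylation, the proposed new step).** Acetaldehyde aldolisation and incomplete hydride transfer could leave the secondary alcohol or o-quinone methide-derived dimers.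
   - Fallback: Skattebøl ortho-formylation of 9 (paraformaldehyde, MgCl₂, Et₃N), then MeMgBr, then MnO₂ oxidation to give 11. This is a stepwise, known route.
2. **Step 2 (lithiation/prenylation).** Cu-mediated SN2′ attack could give reverse (1,1-dimethylallyl) prenyl, and prenyl bromide could undergo Li–Br exchange.
   - Fallback: Cu-catalysed allylation at C2, which has no SN2′ problem, followed by cross-metathesis of the allyl arene with 2-methyl-2-butene (Grubbs II) to give 5.
3. **Step 14 (global deprotection).** The tertiary alcohol, the prenyl group and the chromone ring are all acid-sensitive, and incomplete removal of the four MOM groups is possible.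
   - Fallback: use SEM ethers instead of MOM from step 1 onward (SEMCl; SEM-oxy groups also direct the lithiation), and remove all of them at the end with TBAF/ethylenediamine or MgBr₂, which is non-acidic.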